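The flavone is cut across ring A at C4a–C8a and C5–C6 and across ring C at O1–C2. Ring A carries oxygen at C5, C7 and C8a, mutually meta around the acyl-bearing C4a, which is the pattern a 1,3-dioxygenated butadiene imprints on a 3-alkoxy ynone. In one operation, cycloaromatization of an ethoxy ynone with a bis-silyloxy diene should build ring A, and the C8a phenol so formed should displace the neighbouring β-methoxy group to close ring C. The precursor is a cross-conjugated enol-ether ynone that already holds the MOM-protected diprenyl ring B and the C3 methoxy group; only MOM and O5-ethyl removal follow.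

Key step: step 9

Remark: the tetrasubstituted enol ether made in step 4 is drawn Z (the two methoxy groups cis) and the silyl enol ether and diene of steps 7 and 8 are drawn as single isomers; the other geometric isomers would serve equally, because these geometries are erased when ring A and ring C form.

Step 1
Reactants: 1 methyl 3,5-dibromo-4-hydroxybenzoate
Product: 2 methyl 3,5-dibromo-4-(methoxymethoxy)benzoate
Conditions: MOMCl, K2CO3, acetone, 23 °C
Reagents that add atoms: chloromethyl methyl ether, COCCl
Why: Williamson-type O-alkylation of the acidic 2,6-dibromophenoxide by the highly reactive α-chloro ether should be fast and leaves the ester untouched.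

Step 2
Reactants: 2 methyl 3,5-dibromo-4-(methoxymethoxy)benzoate; 3 4,4,5,5-tetramethyl-2-(3-methylbut-2-en-1-yl)-1,3,2-dioxaborolane (2.6 equiv)
Product: 5 methyl 4-(methoxymethoxy)-3,5-bis(3-methylbut-2-en-1-yl)benzoate, via mono-prenyl bromide 4 (not isolated)
Conditions: Pd(dppf)Cl2 (5 mol %), K3PO4, THF/H2O, 65 °C
Reagents that add atoms: none
Why: Twofold Suzuki–Miyaura coupling of an allylboronate, in which the allyl(aryl)palladium intermediate should equilibrate by σ–π–σ shift and reductively eliminate at the less hindered primary terminus to give the linear prenyl groups.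

Step 3
Reactants: 5 methyl 4-(methoxymethoxy)-3,5-bis(3-methylbut-2-en-1-yl)benzoate; 6 methyl methoxyacetate
Product: 8 methyl 2-methoxy-3-[4-(methoxymethoxy)-3,5-bis(3-methylbut-2-en-1-yl)phenyl]-3-oxopropanoate (racemic), via lithium enolate 7 (not isolated)
Conditions: LiN(i-Pr)2 (2.5 equiv), 6, THF, −78 °C; then 5, −78 → −10 °C; AcOH
Reagents that add atoms: none
Why: Crossed Claisen condensation in which the preformed ester enolate acylates the non-enolizable aryl ester and deprotonation of the β-keto ester by excess enolate drives the reaction; the new stereocentre forms racemic and disappears in step 4.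

Step 4
Reactants: 8 methyl 2-methoxy-3-[4-(methoxymethoxy)-3,5-bis(3-methylbut-2-en-1-yl)phenyl]-3-oxopropanoate
Product: 9 methyl (2Z)-2,3-dimethoxy-3-[4-(methoxymethoxy)-3,5-bis(3-methylbut-2-en-1-yl)phenyl]prop-2-enoate
Conditions: Me2SO4, Cs2CO3, DMF, 0 → 23 °C
Reagents that add atoms: dimethyl sulfate, COS(=O)(=O)OC
Why: O-alkylation of a β-keto ester enolate, directed to the ketone-derived oxygen by the hard electrophile, the loosely bound cesium counter-ion in a dipolar aprotic solvent and the fully substituted α-carbon.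

Step 5
Reactants: 9 methyl (2Z)-2,3-dimethoxy-3-[4-(methoxymethoxy)-3,5-bis(3-methylbut-2-en-1-yl)phenyl]prop-2-enoate
Product: 10 (2Z)-N,2,3-trimethoxy-N-methyl-3-[4-(methoxymethoxy)-3,5-bis(3-methylbut-2-en-1-yl)phenyl]prop-2-enamide
Conditions: MeNH(OMe)·HCl, i-PrMgCl, THF, −20 → 0 °C
Reagents that add atoms: N,O-dimethylhydroxylamine hydrochloride, CNOC.Cl
Why: Weinreb amide formation by direct aminolysis of the ester with the chloromagnesium amide, whose attack at the hindered, electron-rich β-carbon is not expected to compete.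

Step 6
Reactants: 10 (2Z)-N,2,3-trimethoxy-N-methyl-3-[4-(methoxymethoxy)-3,5-bis(3-methylbut-2-en-1-yl)phenyl]prop-2-enamide; 11 ethoxyacetylene
Product: 13 (1Z)-5-ethoxy-1,2-dimethoxy-1-[4-(methoxymethoxy)-3,5-bis(3-methylbut-2-en-1-yl)phenyl]pent-1-en-4-yn-3-one, via lithium ethoxyacetylide 12 (not isolated)
Conditions: 11, n-BuLi, THF, −78 °C; then 10, −78 → −30 °C; pH 7 phosphate buffer, 0 °C
Reagents that add atoms: none
Why: Weinreb ketone synthesis in which the acetylide adds once to the N-methoxy-N-methylamide and the chelated adduct releases the alkoxy ynone only on neutral quench, which also avoids acid-catalysed hydration of the ynol ether.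

Step 7
Reactants: 14 methyl acetoacetate
Product: 15 methyl (2Z)-3-(trimethylsilyloxy)but-2-enoate
Conditions: TMSCl, Et3N, hexane, 23 °C
Reagents that add atoms: chlorotrimethylsilane, C[Si](C)(C)Cl
Why: O-silylation of the enol of a β-keto ester under amine base is the standard silyl enol ether formation.

Step 8
Reactants: 15 methyl (2Z)-3-(trimethylsilyloxy)but-2-enoate
Product: 16 (1Z)-1-methoxy-1,3-bis(trimethylsilyloxy)buta-1,3-diene
Conditions: LiN(i-Pr)2, THF, −78 °C; TMSCl, −78 → 0 °C; non-aqueous work-up
Reagents that add atoms: chlorotrimethylsilane, C[Si](C)(C)Cl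
Why: γ-Deprotonation of the silyloxy crotonate and O-silylation of the resulting dienolate at the ester oxygen (silyl ketene acetal formation) give the bis-silyloxy diene.

Step 9
Reactants: 13 (1Z)-5-ethoxy-1,2-dimethoxy-1-[4-(methoxymethoxy)-3,5-bis(3-methylbut-2-en-1-yl)phenyl]pent-1-en-4-yn-3-one; 16 (1Z)-1-methoxy-1,3-bis(trimethylsilyloxy)buta-1,3-diene (2.5 equiv)
Product: 19 5-ethoxy-7-hydroxy-3-methoxy-2-[4-(methoxymethoxy)-3,5-bis(3-methylbut-2-en-1-yl)phenyl]-4H-chromen-4-one, via cycloadduct 17 (not isolated), via acylresorcinol 18 (not isolated)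
Conditions: toluene (1 M), 70 °C; then K2CO3 (0.5 equiv), MeOH, 23 → 45 °C
Reagents that add atoms: none
Why: Proposed new method: the electron-rich diene 16 should add across the push-pull triple bond of 13, either as a concerted [4+2] cycloaddition or as a Mukaiyama–Michael addition followed by closure of the resulting allenolate onto the carboxyl carbon derived from the ketene acetal, the diene CH2 terminus bonding to the ethoxy-bearing alkyne carbon (C5–C6) and the ketene acetal carbon to the acyl-bearing alkyne carbon (C4a–C8a) to give cyclohexadiene 17; methanolysis of the two silyl ethers then collapses the mixed ketal with loss of methanol and tautomerization delivers acylresorcinol 18. The closest known reaction type is the Diels–Alder cycloaromatization of 1,3-bis(silyloxy)buta-1,3-dienes with acetylenic ketones and esters to acylresorcinols and salicylates, which has not been extended to an ynone whose β-carbon carries an alkoxy group. Ring A is closed in the [4+2] mode, and ring C by 6-endo-trig oxa-Michael attack of the C8a phenoxide on C2 of the β-methoxy enone followed by expulsion of methoxide (O1–C2). No stereocentre survives, the single one of 17 being destroyed on aromatization. The step needs regioselective C1/C4 engagement of the diene at the alkyne: both alkyne carbons are polarity-matched with the diene termini (electrophilic β-carbon with the CH2 terminus, nucleophilic α-carbon with the acetal carbon), the absence of a Lewis acid disfavours the competing C2/C4 condensation at the ketone, and the tetrasubstituted, doubly oxygenated alkene is too hindered and electron-rich to compete as acceptor. Heating is held at 70 °C, below the temperature at which an ethyl ynol ether fragments by retro-ene loss of ethylene, and ring closure is unambiguous because O5 is ethylated and only the C8a hydroxyl is free.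

Step 10
Reactants: 19 5-ethoxy-7-hydroxy-3-methoxy-2-[4-(methoxymethoxy)-3,5-bis(3-methylbut-2-en-1-yl)phenyl]-4H-chromen-4-one
Product: 20 5-ethoxy-7-hydroxy-2-[4-hydroxy-3,5-bis(3-methylbut-2-en-1-yl)phenyl]-3-methoxy-4H-chromen-4-one
Conditions: 3 M HCl (aq), MeOH, 40 °C
Reagents that add atoms: none
Why: Acid-catalysed acetal methanolysis removes the MOM group as dimethoxymethane under dilute acid that should not cyclize the ortho-prenyl phenol, and doing this before the Lewis-acid step keeps MOM-derived electrophiles away from the electron-rich ring A.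

Step 11
Reactants: 20 5-ethoxy-7-hydroxy-2-[4-hydroxy-3,5-bis(3-methylbut-2-en-1-yl)phenyl]-3-methoxy-4H-chromen-4-one
Product: 21 5,7-dihydroxy-2-[4-hydroxy-3,5-bis(3-methylbut-2-en-1-yl)phenyl]-3-methoxy-4H-chromen-4-one (CNP0205726.0)
Conditions: MgI2·OEt2 (5 equiv), THF, 65 °C; then 1 M HCl (aq)
Reagents that add atoms: none
Why: Chelation-assisted ether cleavage in which magnesium bridges the C4 carbonyl and O5 in a six-membered chelate and iodide dealkylates the activated ethyl group by SN2, a neutral protocol of the kind used for 5-O-dealkylation of prenylated flavonoids that should spare the prenyl groups and the less well chelated 3-methoxy group.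

Compound list
1 | methyl 3,5-dibromo-4-hydroxybenzoate | COC(=O)c1cc(Br)c(O)c(Br)c1 | starting material
2 | methyl 3,5-dibromo-4-(methoxymethoxy)benzoate | COCOc1c(Br)cc(C(=O)OC)cc1Br | intermediate
3 | 4,4,5,5-tetramethyl-2-(3-methylbut-2-en-1-yl)-1,3,2-dioxaborolane (prenylboronic acid pinacol ester) | CC(C)=CCB1OC(C)(C)C(C)(C)O1 | starting material
4 | methyl 3-bromo-4-(methoxymethoxy)-5-(3-methylbut-2-en-1-yl)benzoate | COCOc1c(Br)cc(C(=O)OC)cc1CC=C(C)C | intermediate (not isolated)
5 | methyl 4-(methoxymethoxy)-3,5-bis(3-methylbut-2-en-1-yl)benzoate | COCOc1c(CC=C(C)C)cc(C(=O)OC)cc1CC=C(C)C | intermediate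
6 | methyl methoxyacetate | COCC(=O)OC | starting material
7 | lithium enolate of methyl methoxyacetate (drawn in its carbanion form) | [Li+].CO[CH-]C(=O)OC | intermediate (not isolated)
8 | methyl 2-methoxy-3-[4-(methoxymethoxy)-3,5-bis(3-methylbut-2-en-1-yl)phenyl]-3-oxopropanoate (racemic) | COCOc1c(CC=C(C)C)cc(cc1CC=C(C)C)C(=O)C(OC)C(=O)OC | intermediate
9 | methyl (2Z)-2,3-dimethoxy-3-[4-(methoxymethoxy)-3,5-bis(3-methylbut-2-en-1-yl)phenyl]prop-2-enoate | COC(=O)/C(OC)=C(/OC)c1cc(CC=C(C)C)c(OCOC)c(CC=C(C)C)c1 | intermediate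
10 | (2Z)-N,2,3-trimethoxy-N-methyl-3-[4-(methoxymethoxy)-3,5-bis(3-methylbut-2-en-1-yl)phenyl]prop-2-enamide | CON(C)C(=O)/C(OC)=C(/OC)c1cc(CC=C(C)C)c(OCOC)c(CC=C(C)C)c1 | intermediate
11 | ethoxyacetylene (ethoxyethyne) | CCOC#C | starting material
12 | lithium ethoxyacetylide | CCOC#C[Li] | intermediate (not isolated)
13 | (1Z)-5-ethoxy-1,2-dimethoxy-1-[4-(methoxymethoxy)-3,5-bis(3-methylbut-2-en-1-yl)phenyl]pent-1-en-4-yn-3-one | CCOC#CC(=O)/C(OC)=C(/OC)c1cc(CC=C(C)C)c(OCOC)c(CC=C(C)C)c1 | intermediate
14 | methyl acetoacetate | COC(=O)CC(C)=O | starting material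
15 | methyl (2Z)-3-(trimethylsilyloxy)but-2-enoate | COC(=O)/C=C(/C)O[Si](C)(C)C | intermediate
16 | (1Z)-1-methoxy-1,3-bis(trimethylsilyloxy)buta-1,3-diene | CO/C(O[Si](C)(C)C)=C/C(=C)O[Si](C)(C)C | intermediate
17 | (2Z)-1-[2-ethoxy-6-methoxy-4,6-bis(trimethylsilyloxy)cyclohexa-1,4-dien-1-yl]-2,3-dimethoxy-3-[4-(methoxymethoxy)-3,5-bis(3-methylbut-2-en-1-yl)phenyl]prop-2-en-1-one (racemic cycloadduct) | CCOC1=C(C(=O)/C(OC)=C(/OC)c2cc(CC=C(C)C)c(OCOC)c(CC=C(C)C)c2)C(OC)(O[Si](C)(C)C)C=C(O[Si](C)(C)C)C1 | intermediate (not isolated)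
18 | (2Z)-1-(2-ethoxy-4,6-dihydroxyphenyl)-2,3-dimethoxy-3-[4-(methoxymethoxy)-3,5-bis(3-methylbut-2-en-1-yl)phenyl]prop-2-en-1-one | CCOc1cc(O)cc(O)c1C(=O)/C(OC)=C(/OC)c1cc(CC=C(C)C)c(OCOC)c(CC=C(C)C)c1 | intermediate (not isolated)
19 | 5-ethoxy-7-hydroxy-3-methoxy-2-[4-(methoxymethoxy)-3,5-bis(3-methylbut-2-en-1-yl)phenyl]-4H-chromen-4-one | CCOc1cc(O)cc2oc(-c3cc(CC=C(C)C)c(OCOC)c(CC=C(C)C)c3)c(OC)c(=O)c12 | intermediate
20 | 5-ethoxy-7-hydroxy-2-[4-hydroxy-3,5-bis(3-methylbut-2-en-1-yl)phenyl]-3-methoxy-4H-chromen-4-one | CCOc1cc(O)cc2oc(-c3cc(CC=C(C)C)c(O)c(CC=C(C)C)c3)c(OC)c(=O)c12 | intermediate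
21 | 5,7-dihydroxy-2-[4-hydroxy-3,5-bis(3-methylbut-2-en-1-yl)phenyl]-3-methoxy-4H-chromen-4-one (CNP0205726.0) | COc1c(-c2cc(CC=C(C)C)c(O)c(CC=C(C)C)c2)oc2cc(O)cc(O)c2c1=O | target

Total step count: 11. Longest linear sequence: 9 steps (steps 1–6 and 9–11 from 1); the diene branch (steps 7–8) joins at step 9.

Steps most likely to fail

Step 9 (new method). The push-pull alkyne may be too weak a 2π partner below the retro-ene ceiling of the ynol ether. The diene may instead condense through C2 and C4 at the ketone, or displace ethoxide from the alkyne. Ring closure may also stall at the acylresorcinol stage. The fallback is a Baker–Venkataraman route of known chemistry that sets out from ester 5. Saponification (LiOH, THF/MeOH/H2O) should give 4-(methoxymethoxy)-3,5-bis(3-methylbut-2-en-1-yl)benzoic acid F1. Commercial 2-methoxy-1-(2,4,6-trihydroxyphenyl)ethan-1-one is protected at its two non-chelated hydroxyls (MOMCl, i-Pr2NEt, CH2Cl2) to give 1-[2-hydroxy-4,6-bis(methoxymethoxy)phenyl]-2-methoxyethan-1-one F2. Steglich esterification (EDC, DMAP, CH2Cl2) of F2 with F1 should give 2-(2-methoxyacetyl)-3,5-bis(methoxymethoxy)phenyl 4-(methoxymethoxy)-3,5-bis(3-methylbut-2-en-1-yl)benzoate F3. Baker–Venkataraman acyl migration (LiN(SiMe3)2, THF, −20 → 23 °C) should give 1-[2-hydroxy-4,6-bis(methoxymethoxy)phenyl]-2-methoxy-3-[4-(methoxymethoxy)-3,5-bis(3-methylbut-2-en-1-yl)phenyl]propane-1,3-dione F4. Methanolic HCl at 50 °C should then effect cyclodehydration with loss of all three MOM groups, so the sequence comes back to the route at target 21.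

Step 11. SN2 attack of iodide at the ethyl carbon is slower than at a methyl group, so conversion may stall, or demethylation at O3 through the five-membered chelate may compete on prolonged heating. The fallback sets out from 20 and switches to boron-chelate dealkylation on the persilylated substrate. N,O-bis(trimethylsilyl)acetamide (CH2Cl2, 23 °C) should give 5-ethoxy-3-methoxy-7-(trimethylsilyloxy)-2-[3,5-bis(3-methylbut-2-en-1-yl)-4-(trimethylsilyloxy)phenyl]-4H-chromen-4-one F5. BCl3 (CH2Cl2, −78 → −20 °C) should then bind between the C4 carbonyl and O5 and cleave the ethyl group as chloroethane. Because both phenols are silylated, no hydrogen chloride is released to attack the prenyl groups. Work-up with MeOH and aqueous NaHCO3 hydrolyses the borate and silyl ethers and returns to the route at target 21.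

Step 2. Reductive elimination at the tertiary allyl terminus would give 1,1-dimethylallyl (reverse-prenyl) isomers; the coupling may also stall after the first prenyl group or suffer protodebromination. The fallback sets out from 2 and replaces the palladium coupling by aryl-metal alkylation. Bromine–magnesium exchange (i-PrMgCl·LiCl, THF, −20 °C), transmetalation with CuBr·SMe2 and SN2 alkylation of prenyl bromide at its primary carbon should give bromide 4, now isolated. A second cycle of the same three operations (exchange at −10 °C) returns to the route at 5. This fallback makes no compound outside the compound list (F0).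

Further compounds
F1 | step 9 | 4-(methoxymethoxy)-3,5-bis(3-methylbut-2-en-1-yl)benzoic acid | OC(=O)c1cc(CC=C(C)C)c(OCOC)c(CC=C(C)C)c1
F2 | step 9 | 1-[2-hydroxy-4,6-bis(methoxymethoxy)phenyl]-2-methoxyethan-1-one | COCC(=O)c1c(O)cc(OCOC)cc1OCOC
F3 | step 9 | 2-(2-methoxyacetyl)-3,5-bis(methoxymethoxy)phenyl 4-(methoxymethoxy)-3,5-bis(3-methylbut-2-en-1-yl)benzoate | COCC(=O)c1c(OC(=O)c2cc(CC=C(C)C)c(OCOC)c(CC=C(C)C)c2)cc(OCOC)cc1OCOC
F4 | step 9 | 1-[2-hydroxy-4,6-bis(methoxymethoxy)phenyl]-2-methoxy-3-[4-(methoxymethoxy)-3,5-bis(3-methylbut-2-en-1-yl)phenyl]propane-1,3-dione (racemic) | COC(C(=O)c1c(O)cc(OCOC)cc1OCOC)C(=O)c1cc(CC=C(C)C)c(OCOC)c(CC=C(C)C)c1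
F5 | step 11 | 5-ethoxy-3-methoxy-7-(trimethylsilyloxy)-2-[3,5-bis(3-methylbut-2-en-1-yl)-4-(trimethylsilyloxy)phenyl]-4H-chromen-4-one | CCOc1cc(O[Si](C)(C)C)cc2oc(-c3cc(CC=C(C)C)c(O[Si](C)(C)C)c(CC=C(C)C)c3)c(OC)c(=O)c12
F0 | step 2 | none | none
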